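Tetralin numbering: C1 carries the guaiacyl ring, C2 and C3 the CH2OH groups, C4 is the ring CH2, C8a the ring A carbon on C1. Ring B is closed on an enantiopure γ-butyrolactone that already holds C1 (as a benzylic carbinol), C2 and C3. In one flask its enolate carbon C3 is benzylated by a ring A benzyl bromide (C4–C3), then acid ionises the C1 carbinol and ring A captures the cation at C8a, para to the C6 methoxy group (C8a–C1). The step exploits the 1,3-relation of the cation-stabilised C1 and the enolisable C3 (its CH2OH is a masked lactone carbonyl); the single stereocentre C2, set by a D-proline aldol, controls C3 and C1.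

Key step: step 6

Step 1
Reactants: 1 2,3,4-trihydroxybenzaldehyde
Product: 2 4-(benzyloxy)-2,3-dihydroxybenzaldehyde
Conditions: BnBr (1.0 equiv), NaHCO3, DMF, 40 °C
Reagents that add atoms: benzyl bromide, BrCc1ccccc1
Why: The 4-hydroxyl, para to the formyl group, is the most acidic phenol and is not tied up in hydrogen bonding to the carbonyl, so one equivalent of benzyl bromide with a weak base should etherify it selectively (Williamson ether synthesis).

Step 2
Reactants: 2 4-(benzyloxy)-2,3-dihydroxybenzaldehyde
Product: 3 4-(benzyloxy)-2,3-dimethoxybenzaldehyde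
Conditions: MeI (3 equiv), K2CO3, DMF, 50 °C
Reagents that add atoms: iodomethane, CI
Why: Both remaining phenols, including the chelated 2-hydroxyl, should be O-methylated under forcing Williamson conditions, the formyl and benzyl ether groups being inert.

Step 3
Reactants: 3 4-(benzyloxy)-2,3-dimethoxybenzaldehyde
Product: 4 [4-(benzyloxy)-2,3-dimethoxyphenyl]methanol
Conditions: NaBH4, MeOH, 0 °C
Reagents that add atoms: none
Why: Borohydride reduction of an aryl aldehyde to the benzylic alcohol is chemoselective in the presence of the aryl ethers.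

Step 4
Reactants: 4 [4-(benzyloxy)-2,3-dimethoxyphenyl]methanol
Product: 5 1-(benzyloxy)-4-(bromomethyl)-2,3-dimethoxybenzene
Conditions: PBr3 (0.4 equiv), Et2O, 0 °C; used crude at once
Reagents that add atoms: phosphorus tribromide, BrP(Br)Br
Why: Bromination of an alkoxy-substituted benzylic alcohol with PBr3 (displacement of the phosphite ester by bromide) is reliable, and the labile electron-rich bromide should be carried on without purification.

Step 5
Reactants: 6 4-(benzyloxy)-3-methoxybenzaldehyde, 7 methyl 4-oxobutanoate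
Product: 10 (4S)-4-[(S)-[4-(benzyloxy)-3-methoxyphenyl](hydroxy)methyl]oxolan-2-one, via aldol aldehyde 8 (not isolated), via diol ester 9 (not isolated)
Conditions: D-proline (20 mol %), DMF, 4 °C, slow addition of 7; then NaBH4, MeOH, 0 °C; then TsOH (cat.), CH2Cl2, rt
Reagents that add atoms: none
Why: In this proline-catalysed direct cross-aldol reaction the enamine of donor 7 adds to the non-enolisable aldehyde 6 through the closed, hydrogen-bonded transition state, so D-proline sets the α-carbon (later C2) and gives the anti adduct; borohydride reduction of the formyl group and lactonisation through the new primary alcohol then give 10, whose carbinol configuration need not be controlled because that centre is ionised in step 6.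

Step 6
Reactants: 10 (4S)-4-[(S)-[4-(benzyloxy)-3-methoxyphenyl](hydroxy)methyl]oxolan-2-one, 5 1-(benzyloxy)-4-(bromomethyl)-2,3-dimethoxybenzene
Product: 12 (3aS,4R,9aS)-6-(benzyloxy)-4-[4-(benzyloxy)-3-methoxyphenyl]-7,8-dimethoxy-3a,4,9,9a-tetrahydronaphtho[2,3-c]furan-1(3H)-one, via alkylated lactone 11 (not isolated)
Conditions: LiN(SiMe3)2 (2.2 equiv), THF, −78 °C; 5, −78 → −30 °C; then CH2Cl2, TFA (excess), 0 °C → rt, same flask
Reagents that add atoms: none
Why: Two equivalents of LiN(SiMe3)2 turn 10 into its alkoxide–enolate dianion, whose enolate carbon C3 is alkylated by bromide 5 (SN2) on the face anti to the C2 side chain, so C2 sets C3 trans; acidification then ionises the electron-rich benzylic carbinol at C1 to a para-alkoxybenzyl (quinone-methide-like) cation that C8a of ring A captures in an intramolecular Friedel–Crafts alkylation. The closest known reaction types are the trans-selective benzylation of β-substituted γ-butyrolactone enolates used for dibenzylbutyrolactone lignans and the acid-mediated cyclisation of benzylic-hydroxylated dibenzylbutyrolactones to conidendrin-type aryltetralin lactones, which mirrors the ring closure of cyclolignan biosynthesis. Ring B closes as a six-membered ring by attack of the arene on the exocyclic cationic carbon (6-exo-trig with respect to the cation). C1 is set under substrate control: in the chair-like transition state the pendant aryl group lies pseudo-equatorial and trans to the C2 lactone CH2, which should give the all-trans, trans-fused lactone, and since C1 is planar at that stage the carbinol configuration of 10 is irrelevant. The step needs C-alkylation at C3 before any cation exists, which the base-then-acid order secures (in an all-acid union the cation would be intercepted intermolecularly at C8, the electronically preferred site of ring A), and it needs closure at C8a, which the tether enforces because only C8a, para to the C6 methoxy group, is within reach for a six-membered ring.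

Step 7
Reactants: 12 (3aS,4R,9aS)-6-(benzyloxy)-4-[4-(benzyloxy)-3-methoxyphenyl]-7,8-dimethoxy-3a,4,9,9a-tetrahydronaphtho[2,3-c]furan-1(3H)-one
Product: 13 [(1R,2S,3S)-7-(benzyloxy)-1-[4-(benzyloxy)-3-methoxyphenyl]-5,6-dimethoxy-1,2,3,4-tetrahydronaphthalene-2,3-diyl]dimethanol
Conditions: LiAlH4, THF, 0 °C → rt
Reagents that add atoms: none
Why: Hydride reduction of the γ-lactone should give the 1,4-diol without touching the three stereocentres or the aryl and benzyl ethers.

Step 8
Reactants: 13 [(1R,2S,3S)-7-(benzyloxy)-1-[4-(benzyloxy)-3-methoxyphenyl]-5,6-dimethoxy-1,2,3,4-tetrahydronaphthalene-2,3-diyl]dimethanol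
Product: 14 4-[(1R,2S,3S)-7-hydroxy-2,3-bis(hydroxymethyl)-5,6-dimethoxy-1,2,3,4-tetrahydronaphthalen-1-yl]-2-methoxyphenol
Conditions: H2 (1 atm), 10% Pd/C, EtOAc/MeOH, rt
Reagents that add atoms: none
Why: Catalytic hydrogenolysis should cleave both aryl benzyl ethers to the free phenols, while the diarylmethine C1–H, the methyl ethers and the primary alcohols are inert under these mild conditions.

Compound list
1 | 2,3,4-trihydroxybenzaldehyde | O=Cc1ccc(O)c(O)c1O | starting material
2 | 4-(benzyloxy)-2,3-dihydroxybenzaldehyde | O=Cc1ccc(OCc2ccccc2)c(O)c1O | intermediate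
3 | 4-(benzyloxy)-2,3-dimethoxybenzaldehyde | COc1c(C=O)ccc(OCc2ccccc2)c1OC | intermediate
4 | [4-(benzyloxy)-2,3-dimethoxyphenyl]methanol | COc1c(CO)ccc(OCc2ccccc2)c1OC | intermediate
5 | 1-(benzyloxy)-4-(bromomethyl)-2,3-dimethoxybenzene | COc1c(CBr)ccc(OCc2ccccc2)c1OC | intermediate
6 | 4-(benzyloxy)-3-methoxybenzaldehyde | COc1cc(C=O)ccc1OCc1ccccc1 | starting material
7 | methyl 4-oxobutanoate | COC(=O)CCC=O | starting material
8 | methyl (3R,4S)-4-[4-(benzyloxy)-3-methoxyphenyl]-3-formyl-4-hydroxybutanoate | COC(=O)C[C@@H](C=O)[C@H](O)c1ccc(OCc2ccccc2)c(OC)c1 | intermediate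
9 | methyl (3S,4S)-4-[4-(benzyloxy)-3-methoxyphenyl]-4-hydroxy-3-(hydroxymethyl)butanoate | COC(=O)C[C@@H](CO)[C@H](O)c1ccc(OCc2ccccc2)c(OC)c1 | intermediate
10 | (4S)-4-[(S)-[4-(benzyloxy)-3-methoxyphenyl](hydroxy)methyl]oxolan-2-one | O=C1C[C@@H](CO1)[C@H](O)c1ccc(OCc2ccccc2)c(OC)c1 | intermediate
11 | (3S,4S)-3-[[4-(benzyloxy)-2,3-dimethoxyphenyl]methyl]-4-[(S)-[4-(benzyloxy)-3-methoxyphenyl](hydroxy)methyl]oxolan-2-one | O=C1OC[C@@H]([C@H](O)c2ccc(OCc3ccccc3)c(OC)c2)[C@@H]1Cc1ccc(OCc2ccccc2)c(OC)c1OC | intermediate
12 | (3aS,4R,9aS)-6-(benzyloxy)-4-[4-(benzyloxy)-3-methoxyphenyl]-7,8-dimethoxy-3a,4,9,9a-tetrahydronaphtho[2,3-c]furan-1(3H)-one | COc1cc([C@@H]2c3cc(OCc4ccccc4)c(OC)c(OC)c3C[C@H](C(=O)O5)[C@H]2C5)ccc1OCc1ccccc1 | intermediate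
13 | [(1R,2S,3S)-7-(benzyloxy)-1-[4-(benzyloxy)-3-methoxyphenyl]-5,6-dimethoxy-1,2,3,4-tetrahydronaphthalene-2,3-diyl]dimethanol | COc1cc([C@@H]2c3cc(OCc4ccccc4)c(OC)c(OC)c3C[C@H](CO)[C@H]2CO)ccc1OCc1ccccc1 | intermediate
14 | 4-[(1R,2S,3S)-7-hydroxy-2,3-bis(hydroxymethyl)-5,6-dimethoxy-1,2,3,4-tetrahydronaphthalen-1-yl]-2-methoxyphenol | COc1cc([C@@H]2c3cc(O)c(OC)c(OC)c3C[C@H](CO)[C@H]2CO)ccc1O | target

Total step count: 8. Longest linear sequence: 7 steps (steps 1–4, then 6, 7 and 8).

Steps most likely to fail

Step 6. The Friedel–Crafts closure may be slow, because C8a lies para to a methoxy group that is twisted out of conjugation by its two ortho neighbours. Acidolysis of the benzyl ethers or elimination at C1 could then compete. The fallback separates the two bond formations and closes the ring at the diol oxidation level. It sets out from 10: the alkylation with 5 is quenched under neutral conditions and 11 is isolated. LiAlH4 (THF, 0 °C) then reduces 11 to (1S,2S,3S)-3-[[4-(benzyloxy)-2,3-dimethoxyphenyl]methyl]-1-[4-(benzyloxy)-3-methoxyphenyl]-2-(hydroxymethyl)butane-1,4-diol F1. Acid (TFA in CH2Cl2, or HCO2H) should convert F1 into the tetralin: the C1 cation can be stored reversibly as the tetrahydrofuran ether with the C3 hydroxymethyl group and should funnel to the carbocycle, as in the acid-induced furan-to-tetralin isomerisation of lariciresinol-type lignans. The route is rejoined at 13.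

Step 5. The electron-rich aldehyde 6 is a weak acceptor, so conversion may be low while donor 7 is consumed by self-aldolisation. The fallback is an auxiliary-controlled aldol that sets out from 6. (R)-4-Benzyloxazolidin-2-one is N-acylated (n-BuLi, methyl 4-chloro-4-oxobutanoate, THF, −78 °C) to methyl 4-[(4R)-4-benzyl-2-oxo-1,3-oxazolidin-3-yl]-4-oxobutanoate F2. Its dibutylboron enolate (Bu2BOTf, i-Pr2NEt, CH2Cl2, −78 °C) should add to 6 in an Evans syn-aldol reaction to give methyl (3R,4R)-3-[(4R)-4-benzyl-2-oxo-1,3-oxazolidine-3-carbonyl]-4-[4-(benzyloxy)-3-methoxyphenyl]-4-hydroxybutanoate F3. LiBH4 (THF/MeOH, 0 °C) removes the auxiliary reductively to methyl (3S,4R)-4-[4-(benzyloxy)-3-methoxyphenyl]-4-hydroxy-3-(hydroxymethyl)butanoate F4, which lactonises (TsOH cat.) to (4S)-4-[(R)-[4-(benzyloxy)-3-methoxyphenyl](hydroxy)methyl]oxolan-2-one F5, the C1 epimer of 10. F5 is taken through the conditions of step 6 unchanged. Its alkylation product, (3S,4S)-3-[[4-(benzyloxy)-2,3-dimethoxyphenyl]methyl]-4-[(R)-[4-(benzyloxy)-3-methoxyphenyl](hydroxy)methyl]oxolan-2-one F6, ionises at C1 to the same cation as 11, so the route is rejoined at 12.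

Step 1. Site selectivity among three phenols may be poor, with alkylation at the 3-hydroxyl or double benzylation. The fallback builds the ring A oxygen pattern by C–H oxidation and sets out from 6. The formyl group is masked in situ as its α-amino alkoxide (LiN(Me)CH2CH2NMe2, THF, −20 °C), and directed ortho-lithiation (n-BuLi) should then occur at the position between the masked formyl and the methoxy group. Borylation and oxidation (B(OMe)3, then H2O2/AcOH) give 4-(benzyloxy)-2-hydroxy-3-methoxybenzaldehyde F7. O-Methylation (MeI, K2CO3, DMF) rejoins the route at 3.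

Further compounds
F1 | step 6 | (1S,2S,3S)-3-[[4-(benzyloxy)-2,3-dimethoxyphenyl]methyl]-1-[4-(benzyloxy)-3-methoxyphenyl]-2-(hydroxymethyl)butane-1,4-diol | COc1cc([C@@H](O)[C@H](CO)[C@@H](CO)Cc2ccc(OCc3ccccc3)c(OC)c2OC)ccc1OCc1ccccc1
F2 | step 5 | methyl 4-[(4R)-4-benzyl-2-oxo-1,3-oxazolidin-3-yl]-4-oxobutanoate | COC(=O)CCC(=O)N1[C@H](Cc2ccccc2)COC1=O
F3 | step 5 | methyl (3R,4R)-3-[(4R)-4-benzyl-2-oxo-1,3-oxazolidine-3-carbonyl]-4-[4-(benzyloxy)-3-methoxyphenyl]-4-hydroxybutanoate | COC(=O)C[C@H]([C@@H](O)c1ccc(OCc2ccccc2)c(OC)c1)C(=O)N1[C@H](Cc2ccccc2)COC1=O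
F4 | step 5 | methyl (3S,4R)-4-[4-(benzyloxy)-3-methoxyphenyl]-4-hydroxy-3-(hydroxymethyl)butanoate | COC(=O)C[C@@H](CO)[C@@H](O)c1ccc(OCc2ccccc2)c(OC)c1
F5 | step 5 | (4S)-4-[(R)-[4-(benzyloxy)-3-methoxyphenyl](hydroxy)methyl]oxolan-2-one | O=C1C[C@@H](CO1)[C@@H](O)c1ccc(OCc2ccccc2)c(OC)c1
F6 | step 5 | (3S,4S)-3-[[4-(benzyloxy)-2,3-dimethoxyphenyl]methyl]-4-[(R)-[4-(benzyloxy)-3-methoxyphenyl](hydroxy)methyl]oxolan-2-one | O=C1OC[C@@H]([C@@H](O)c2ccc(OCc3ccccc3)c(OC)c2)[C@@H]1Cc1ccc(OCc2ccccc2)c(OC)c1OC
F7 | step 1 | 4-(benzyloxy)-2-hydroxy-3-methoxybenzaldehyde | O=Cc1ccc(OCc2ccccc2)c(OC)c1O
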